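## Analysis of the target

The target is an isoflavone. Ring A is a benzo ring with hydroxyls at C5 and C7, fused to the 4-pyranone ring C (O1, C2–C4, C4a, C8a), and ring C carries ring B at C3. Ring B is fused across C4'–C5' to a 2,2-dimethyl-2H-pyran (ring D, O1''–C4''), and bears a free hydroxyl at C3' and a 3-methylbut-2-enyl (prenyl) group at C2'. There is no stereocentre; the ring D olefin is cis by constraint and the prenyl olefin carries two identical methyl groups, so no configuration has to be controlled. The sensitive groups are the electron-rich ring D olefin and the prenyl olefin (acid, electrophiles, oxidants, hydrogenation), the prenyl group next to the free O3'–H (acid closes it to a chroman), C2 of ring C (a Michael acceptor that hard nucleophiles can open), and three phenols. The difficulty is twofold: ring B carries five contiguous substituents (C1' aryl, C2' prenyl, C3' OH, C4' O, C5' C) that must each be placed regioselectively, and all three phenols have to be freed at the end without acid, hydride, hydrogen or oxidant. The strategy rests on ring A: O1 (at C8a), O5 and O7 occupy the two ortho positions and the para position of C4a relative to the C4 carbonyl. A 2,4,6-trifluorobenzoyl group therefore maps exactly onto ring A: one ortho fluoride is displaced by the enol oxygen to close ring C, and the two that remain sit at C5 and C7, still activated by the same carbonyl for exchange against oxygen. Because the trifluorophenyl ring is symmetric, the closure has no regiochemical choice to make.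

## Retrosynthetic reasoning

Ring B intermediates are named as 2H-chromenes; chromene C6, C7, C8, C8a, C4a correspond to C1', C2', C3', C4', C5'.

**27 to 26.** The three phenolic O–H bonds (O5, O7, O3') are traced back to allyl ethers in 26. Allyl is the one phenol protecting group that leaves under neutral conditions with zerovalent palladium and an amine scavenger, which the prenyl group, ring D and the ortho-prenyl phenol all tolerate. One operation frees all three.

**26 to 22 and 24.** The C5–O and C7–O bonds are cut back to C–F bonds of 22, with the oxygen coming from allyloxide 24 (made from 23). These two carbons are ortho and para to the C4 carbonyl, so they accept an alkoxide by addition–elimination; the monosubstituted compound 25 lies on the way. An alkoxide rather than hydroxide is used so that no phenoxide forms and the ring stays electrophilic for the second exchange.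

**22 to 19 (key disconnection).** The O1–C8a bond is cut, opening ring C to the hydroxymethylene ketone 19. Forward, the enolate oxygen of 19 has to displace one ortho fluoride of its own aroyl group. This is the only bond of ring C that can be formed from a symmetric, commercially simple ring A precursor without any regiochemical issue, and it is formed under mild carbonate conditions that spare every olefin.

**19 to 17.** The C2–C3 bond is cut: C2 is a formyl carbon delivered to the enolate 18 of the benzyl aryl ketone 17 by a crossed Claisen condensation. The benzylic, aroyl-activated methylene of 17 is the only acidic site.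

**17 to 13 and 14.** The C4–C4a bond is cut between the N-methoxy-N-methylamide 13 and the aryllithium 15 derived from 14. Lithiation of 14 can occur only between two fluorines and all three such positions are equivalent. The amide stops the addition at the ketone stage.

**13 to 8.** The O3' allyl group of 13 is removed to phenol 12. The C2'–prenyl bond of 12 is then traced to the O3' 1,1-dimethylallyl ether 10, since an aromatic Claisen rearrangement delivers a normal prenyl group to the only free ortho position of O3'. Ether 10 comes from the propargyl ether 9 by semi-hydrogenation, and 9 from phenol 8 and chloride 2. This O-to-C transfer avoids direct C-prenylation, which has no regiocontrol.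

**8 to 6.** The amide of 8 is made from acid 7. Acid 7 arises from ester 6 by nucleophilic cleavage of both the O3' methyl ether and the methyl ester in one step; Lewis acids are excluded because ring D is a tertiary allylic ether.

**6 to 1 and 2.** Ring D is opened at C5'–C4'' and O4'–C2'' to the aryl propargyl ether 3, made from phenol 1 and chloride 2. In 1 the O4' hydroxyl is free and O3' is blocked as its methyl ether, so the propargyl Claisen can go only to C5'. Compound 1 already carries the C1' acetic acid chain. A halide at C1' was not used, because its later homologation by palladium-catalysed enolate coupling would collide with the allyl ether of 13.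

## Alternatives that were turned down

**Alternative 1:** Ring C is cut at C3–C4 and O1–C2. The morpholine enamine A2 of the ring B arylacetaldehyde would be C-acylated by 2,4,6-triacetoxybenzoyl chloride A3; carbonate in methanol in the same flask would strip the acetates, and an ortho phenoxide would add to the aminomethylene carbon and expel morpholine, giving the 3'-silyl ether A1 of the target.
- For: two bonds of ring C form in one flask, O5 and O7 arrive as oxygen, A3 is symmetric, and only a silyl ether remains to be removed. On step economy after the key step this is stronger than the chosen route.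
- Against: A3 is a doubly ortho-substituted acid chloride bearing three aryl acetates that are themselves acyl donors toward the enamine and toward liberated morpholine. N-acylation competes with C-acylation. A2 requires an enolisable arylacetaldehyde that self-condenses and oxidises easily.
- Comparison: the chosen route forms C4–C4a from a stable, symmetric aryllithium and an amide that cannot over-add, with nothing base-labile on ring A. It pays for this with one formylation and one fluoride-exchange step.

**Alternative 2:** Ring D is cut last, at C5'–C4'' and O4'–C2''. Heating the O4' 1,1-dimethylpropargyl ether A5 of the fully assembled, tris(methoxymethyl)-protected isoflavone would give the pyran A4 by Claisen shift and oxa-6π closure.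
- For: this pericyclic cascade is very dependable, only one ortho position is free, and ring D would be exposed to few steps. On that last point it is stronger than the chosen route, which carries ring D from step 2.
- Against: it solves neither ring C nor the substitution of ring B. The isoflavone and the prenyl group must be built first, with O4' distinguished from three other phenols. The acetal groups of A4 must finally be removed with acid, exactly when the prenyl group sits next to the free O3'–H and ring D is present.
- Comparison: the chosen route uses the same cascade at step 2 on a simple ester and ends without acid.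

**Alternative 3:** Ring C is cut at C4–C4a as an electrophilic acylation. The β-aryloxy acrylamide A7, built on a symmetric 3,5-bis(allyloxy)phenyl ether, would be activated with triflic anhydride and 2-fluoropyridine; the ring A carbon ortho to the vinyl ether oxygen would attack the iminium carbon, and water would release the ketone, giving A6, which is identical with 26.
- For: ring A is symmetric and highly nucleophilic, O5 and O7 are oxygen from the start, and 26 is reached without fluoride exchange. This is stronger on step count at the end.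
- Against: a triflyl iminium electrophile and the triflic acid formed beside it must coexist with the ring D olefin, the prenyl olefin, three allyl ethers, an enol ether and the electron-rich ring B. A7 also needs a geometrically defined β-aryloxy acrylamide.
- Comparison: the chosen closure reverses the polarity, making ring A the electrophile and oxygen the nucleophile, and runs under carbonate base, which every olefin in the molecule tolerates.

Key step: step 11

Remark on the chemistry: 19 is drawn as the hydrogen-bonded (Z)-enol of a β-ketoaldehyde; its tautomers interconvert and give the same enolate 20. Compounds 11, 16 and 21 are transient and racemic where they hold an sp3 centre.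

## Route

**Step 1**
Reactants: 1 methyl 2-(4-hydroxy-3-methoxyphenyl)acetate (methyl homovanillate); 2 3-chloro-3-methylbut-1-yne
Product: 3 methyl 2-{3-methoxy-4-[(2-methylbut-3-yn-2-yl)oxy]phenyl}acetate
Conditions: CuCl2·2H2O (cat.), DBU, MeCN, 0 °C to rt
Reagents that add atoms: none
Why: Copper-catalysed O-alkylation of a phenol with a tertiary propargylic chloride is the standard entry to aryl 1,1-dimethylpropargyl ethers; only O4' is free and DBU does not enolise the ester.

**Step 2**
Reactants: 3 methyl 2-{3-methoxy-4-[(2-methylbut-3-yn-2-yl)oxy]phenyl}acetate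
Product: 6 methyl 2-(8-methoxy-2,2-dimethyl-2H-chromen-6-yl)acetate, via ortho-allenylphenol 4 (not isolated), via ortho-quinone methide 5 (not isolated)
Conditions: PhNEt2, 185 °C
Reagents that add atoms: none
Why: Aromatic propargyl Claisen rearrangement and enolisation should give 4, a 1,5-hydrogen shift 5, and oxa-6π electrocyclisation ring D; C5' is the only unsubstituted ortho position of O4', and a shift to the methoxy-bearing carbon is reversible and unproductive.

**Step 3**
Reactants: 6 methyl 2-(8-methoxy-2,2-dimethyl-2H-chromen-6-yl)acetate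
Product: 7 2-(8-hydroxy-2,2-dimethyl-2H-chromen-6-yl)acetic acid
Conditions: NaSEt (excess), DMF, 120 °C; then cold aq. HCl to pH 3
Reagents that add atoms: none
Why: Thiolate SN2 demethylation cleaves the aryl methyl ether and, as intended, the methyl ester; the conditions are basic and non-oxidising, so the tertiary allylic ether of ring D, which a Lewis acid would ionise, should be untouched.

**Step 4**
Reactants: 7 2-(8-hydroxy-2,2-dimethyl-2H-chromen-6-yl)acetic acid
Product: 8 2-(8-hydroxy-2,2-dimethyl-2H-chromen-6-yl)-N-methoxy-N-methylacetamide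
Conditions: MeNHOMe·HCl, EDC·HCl, HOBt, i-Pr2NEt, CH2Cl2, 0 °C to rt
Reagents that add atoms: N,O-dimethylhydroxylamine hydrochloride, CNOC.Cl
Why: Carbodiimide amide coupling; the amine outcompetes the phenol for the active ester and aminolyses any aryl ester formed, giving the amide that will later stop aryllithium addition at the ketone.

**Step 5**
Reactants: 8 2-(8-hydroxy-2,2-dimethyl-2H-chromen-6-yl)-N-methoxy-N-methylacetamide; 2 3-chloro-3-methylbut-1-yne
Product: 9 2-{2,2-dimethyl-8-[(2-methylbut-3-yn-2-yl)oxy]-2H-chromen-6-yl}-N-methoxy-N-methylacetamide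
Conditions: CuCl2·2H2O (cat.), DBU, MeCN, 0 °C to rt
Reagents that add atoms: none
Why: The same copper-catalysed propargylation as in step 1, now on O3'; the amide α-hydrogens are not acidic enough for DBU.

**Step 6**
Reactants: 9 2-{2,2-dimethyl-8-[(2-methylbut-3-yn-2-yl)oxy]-2H-chromen-6-yl}-N-methoxy-N-methylacetamide
Product: 10 2-{2,2-dimethyl-8-[(2-methylbut-3-en-2-yl)oxy]-2H-chromen-6-yl}-N-methoxy-N-methylacetamide
Conditions: H2 (1 atm, 1 equiv), Pd/CaCO3 poisoned with Pb(OAc)2, quinoline, EtOAc, rt
Reagents that add atoms: none
Why: Lindlar semi-hydrogenation of a terminal alkyne; with the poisoned catalyst and one equivalent of hydrogen the cis-disubstituted ring D olefin and the N–O bond should be spared.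

**Step 7**
Reactants: 10 2-{2,2-dimethyl-8-[(2-methylbut-3-en-2-yl)oxy]-2H-chromen-6-yl}-N-methoxy-N-methylacetamide
Product: 12 2-[8-hydroxy-2,2-dimethyl-7-(3-methylbut-2-en-1-yl)-2H-chromen-6-yl]-N-methoxy-N-methylacetamide, via cyclohexadienone 11 (not isolated)
Conditions: PhNEt2, 130 °C
Reagents that add atoms: none
Why: Aromatic Claisen rearrangement with allylic transposition turns the 1,1-dimethylallyl ether into a normal prenyl group at C2', the only ortho position of O3' that bears hydrogen; tautomerisation of 11 is irreversible and the basic solvent suppresses chroman formation.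

**Step 8**
Reactants: 12 2-[8-hydroxy-2,2-dimethyl-7-(3-methylbut-2-en-1-yl)-2H-chromen-6-yl]-N-methoxy-N-methylacetamide
Product: 13 2-[8-(allyloxy)-2,2-dimethyl-7-(3-methylbut-2-en-1-yl)-2H-chromen-6-yl]-N-methoxy-N-methylacetamide
Conditions: allyl bromide, K2CO3, DMF, rt
Reagents that add atoms: allyl bromide, C=CCBr
Why: Williamson etherification; allyl survives the organolithium, enolate and alkoxide steps ahead and leaves at the end together with the O5 and O7 allyl groups.

**Step 9**
Reactants: 13 2-[8-(allyloxy)-2,2-dimethyl-7-(3-methylbut-2-en-1-yl)-2H-chromen-6-yl]-N-methoxy-N-methylacetamide; 14 1,3,5-trifluorobenzene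
Product: 17 2-[8-(allyloxy)-2,2-dimethyl-7-(3-methylbut-2-en-1-yl)-2H-chromen-6-yl]-1-(2,4,6-trifluorophenyl)ethan-1-one, via 2,4,6-trifluorophenyllithium 15 (not isolated), via lithium hemiaminal alkoxide 16 (not isolated)
Conditions: 14 (2.5 equiv), n-BuLi, THF, −78 °C; then 13 added slowly, −78 °C; AcOH quench at −78 °C
Reagents that add atoms: none
Why: Deprotonation of 14 between two fluorines (three equivalent sites) gives 15, which is stable at −78 °C; its addition to the N-methoxy-N-methylamide gives chelate 16, which holds until the quench, so the ketone cannot add a second aryl group (Weinreb ketone synthesis). Excess 15 and low temperature are meant to favour addition over enolisation of the amide.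

**Step 10**
Reactants: 17 2-[8-(allyloxy)-2,2-dimethyl-7-(3-methylbut-2-en-1-yl)-2H-chromen-6-yl]-1-(2,4,6-trifluorophenyl)ethan-1-one
Product: 19 (Z)-2-[8-(allyloxy)-2,2-dimethyl-7-(3-methylbut-2-en-1-yl)-2H-chromen-6-yl]-3-hydroxy-1-(2,4,6-trifluorophenyl)prop-2-en-1-one, via lithium enolate 18 (not isolated)
Conditions: LiN(SiMe3)2, THF, −78 °C; HCO2Et, −78 to 0 °C; then cold aq. HCl to pH 4
Reagents that add atoms: ethyl formate, CCOC=O
Why: Crossed Claisen condensation (formylation) of enolate 18; the product is held as its chelated enolate, whose ring is deactivated toward the ethoxide set free, and the mild acid quench should release the hydrogen-bonded (Z)-enol.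

**Step 11**
Reactants: 19 (Z)-2-[8-(allyloxy)-2,2-dimethyl-7-(3-methylbut-2-en-1-yl)-2H-chromen-6-yl]-3-hydroxy-1-(2,4,6-trifluorophenyl)prop-2-en-1-one
Product: 22 3-[8-(allyloxy)-2,2-dimethyl-7-(3-methylbut-2-en-1-yl)-2H-chromen-6-yl]-5,7-difluoro-4H-chromen-4-one, via potassium enolate 20 (not isolated), via fluoride σ-adduct 21 (not isolated)
Conditions: K2CO3, dry DMF (0.02 M), rt to 50 °C
Reagents that add atoms: none
Why: K2CO3 deprotonates the vinylogous acid 19 to enolate 20. After rotation about C3–C4, the terminal enolate oxygen, which lies cis to the aroyl group across C2=C3, adds to an ortho C–F carbon (C8a) through a six-membered transition state; counted against the C8a=C8 bond of the arene this is a 6-exo-trig closure. The anionic σ-adduct 21 is stabilised by the C4 carbonyl and by the two other fluorines and loses fluoride to restore the arene (addition–elimination, SNAr). The closest known reaction type is the cyclisation of ortho-fluoroaroyl β-dicarbonyl enolates and enaminones to chromones and 4-quinolones. Ring C closes by O1–C8a bond formation and no stereocentre is created. The step needs oxygen rather than carbon attack and ortho rather than para displacement: carbon attack would require a four-membered ring, the para fluoride is out of intramolecular reach (dilution holds back the intermolecular reaction), and the two ortho fluorides are equivalent by symmetry, so one chromone should form. The fluorides left behind sit at C5 and C7.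

**Step 12**
Reactants: 22 3-[8-(allyloxy)-2,2-dimethyl-7-(3-methylbut-2-en-1-yl)-2H-chromen-6-yl]-5,7-difluoro-4H-chromen-4-one; 23 allyl alcohol
Product: 26 5,7-bis(allyloxy)-3-[8-(allyloxy)-2,2-dimethyl-7-(3-methylbut-2-en-1-yl)-2H-chromen-6-yl]-4H-chromen-4-one, via sodium allyloxide 24 (not isolated), via 7-allyloxy-5-fluoro isoflavone 25 (not isolated)
Conditions: 23 (2.4 equiv), NaH, dry THF/DMF, 0 °C; then 22, 0 °C to rt
Reagents that add atoms: none
Why: Intermolecular SNAr of carbonyl-activated aryl fluorides by an alkoxide; the unhindered para fluoride at C7 should go first in a dipolar medium (25), then the ortho fluoride at C5. An alkoxide keeps ring A neutral and electrophilic for the second exchange, and anhydrous conditions keep any addition at C2 reversible.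

**Step 13**
Reactants: 26 5,7-bis(allyloxy)-3-[8-(allyloxy)-2,2-dimethyl-7-(3-methylbut-2-en-1-yl)-2H-chromen-6-yl]-4H-chromen-4-one
Product: 27 5,7-dihydroxy-3-[8-hydroxy-2,2-dimethyl-7-(3-methylbut-2-en-1-yl)-2H-chromen-6-yl]-4H-chromen-4-one
Conditions: Pd(PPh3)4 (5 mol %), morpholine, THF, rt
Reagents that add atoms: none
Why: Tsuji–Trost deallylation: zerovalent palladium ionises the three aryl allyl ethers to π-allyl complexes that morpholine captures; the conditions are neutral and non-reducing, so the prenyl group, ring D and the ortho-prenyl phenol should survive.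

## Compound list

1 | methyl 2-(4-hydroxy-3-methoxyphenyl)acetate (methyl homovanillate) | COC(=O)Cc1ccc(O)c(OC)c1 | starting material
2 | 3-chloro-3-methylbut-1-yne | CC(C)(Cl)C#C | starting material
3 | methyl 2-{3-methoxy-4-[(2-methylbut-3-yn-2-yl)oxy]phenyl}acetate | COC(=O)Cc1ccc(OC(C)(C)C#C)c(OC)c1 | intermediate
4 | methyl 2-[4-hydroxy-3-methoxy-5-(3-methylbuta-1,2-dien-1-yl)phenyl]acetate (not isolated) | COC(=O)Cc1cc(OC)c(O)c(C=C=C(C)C)c1 | intermediate
5 | methyl 2-[5-methoxy-3-(3-methylbut-2-en-1-ylidene)-4-oxocyclohexa-1,5-dien-1-yl]acetate (not isolated) | COC(=O)CC1=CC(=CC=C(C)C)C(=O)C(OC)=C1 | intermediate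
6 | methyl 2-(8-methoxy-2,2-dimethyl-2H-chromen-6-yl)acetate | COC(=O)Cc1cc(OC)c2OC(C)(C)C=Cc2c1 | intermediate
7 | 2-(8-hydroxy-2,2-dimethyl-2H-chromen-6-yl)acetic acid | OC(=O)Cc1cc(O)c2OC(C)(C)C=Cc2c1 | intermediate
8 | 2-(8-hydroxy-2,2-dimethyl-2H-chromen-6-yl)-N-methoxy-N-methylacetamide | CON(C)C(=O)Cc1cc(O)c2OC(C)(C)C=Cc2c1 | intermediate
9 | 2-{2,2-dimethyl-8-[(2-methylbut-3-yn-2-yl)oxy]-2H-chromen-6-yl}-N-methoxy-N-methylacetamide | CON(C)C(=O)Cc1cc(OC(C)(C)C#C)c2OC(C)(C)C=Cc2c1 | intermediate
10 | 2-{2,2-dimethyl-8-[(2-methylbut-3-en-2-yl)oxy]-2H-chromen-6-yl}-N-methoxy-N-methylacetamide | CON(C)C(=O)Cc1cc(OC(C)(C)C=C)c2OC(C)(C)C=Cc2c1 | intermediate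
11 | 2-[2,2-dimethyl-7-(3-methylbut-2-en-1-yl)-8-oxo-7,8-dihydro-2H-chromen-6-yl]-N-methoxy-N-methylacetamide (racemic, not isolated) | CON(C)C(=O)CC1=CC2=C(OC(C)(C)C=C2)C(=O)C1CC=C(C)C | intermediate
12 | 2-[8-hydroxy-2,2-dimethyl-7-(3-methylbut-2-en-1-yl)-2H-chromen-6-yl]-N-methoxy-N-methylacetamide | CON(C)C(=O)Cc1cc2C=CC(C)(C)Oc2c(O)c1CC=C(C)C | intermediate
13 | 2-[8-(allyloxy)-2,2-dimethyl-7-(3-methylbut-2-en-1-yl)-2H-chromen-6-yl]-N-methoxy-N-methylacetamide | CON(C)C(=O)Cc1cc2C=CC(C)(C)Oc2c(OCC=C)c1CC=C(C)C | intermediate
14 | 1,3,5-trifluorobenzene | Fc1cc(F)cc(F)c1 | starting material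
15 | 2,4,6-trifluorophenyllithium (not isolated) | [Li]c1c(F)cc(F)cc1F | intermediate
16 | lithium 2-[8-(allyloxy)-2,2-dimethyl-7-(3-methylbut-2-en-1-yl)-2H-chromen-6-yl]-1-[methoxy(methyl)amino]-1-(2,4,6-trifluorophenyl)ethan-1-olate (racemic, not isolated) | [Li]OC(Cc1cc2C=CC(C)(C)Oc2c(OCC=C)c1CC=C(C)C)(N(C)OC)c1c(F)cc(F)cc1F | intermediate
17 | 2-[8-(allyloxy)-2,2-dimethyl-7-(3-methylbut-2-en-1-yl)-2H-chromen-6-yl]-1-(2,4,6-trifluorophenyl)ethan-1-one | O=C(Cc1cc2C=CC(C)(C)Oc2c(OCC=C)c1CC=C(C)C)c1c(F)cc(F)cc1F | intermediate
18 | lithium (Z)-enolate of 17 (not isolated) | [Li]O/C(=C\c1cc2C=CC(C)(C)Oc2c(OCC=C)c1CC=C(C)C)c1c(F)cc(F)cc1F | intermediate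
19 | (Z)-2-[8-(allyloxy)-2,2-dimethyl-7-(3-methylbut-2-en-1-yl)-2H-chromen-6-yl]-3-hydroxy-1-(2,4,6-trifluorophenyl)prop-2-en-1-one | O/C=C(\C(=O)c1c(F)cc(F)cc1F)c1cc2C=CC(C)(C)Oc2c(OCC=C)c1CC=C(C)C | intermediate
20 | potassium enolate of 19 (not isolated) | [K+].[O-]/C=C(\C(=O)c1c(F)cc(F)cc1F)c1cc2C=CC(C)(C)Oc2c(OCC=C)c1CC=C(C)C | intermediate
21 | potassium 3-[8-(allyloxy)-2,2-dimethyl-7-(3-methylbut-2-en-1-yl)-2H-chromen-6-yl]-5,7,8a-trifluoro-8aH-chromen-4-olate (σ-adduct, racemic, not isolated) | [K+].[O-]C1=C2C(F)=CC(F)=CC2(F)OC=C1c1cc2C=CC(C)(C)Oc2c(OCC=C)c1CC=C(C)C | intermediate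
22 | 3-[8-(allyloxy)-2,2-dimethyl-7-(3-methylbut-2-en-1-yl)-2H-chromen-6-yl]-5,7-difluoro-4H-chromen-4-one | Fc1cc(F)c2c(c1)occ(-c1cc3C=CC(C)(C)Oc3c(OCC=C)c1CC=C(C)C)c2=O | intermediate
23 | allyl alcohol (prop-2-en-1-ol) | C=CCO | starting material
24 | sodium prop-2-en-1-olate (sodium allyloxide, not isolated) | [Na+].[O-]CC=C | intermediate
25 | 7-(allyloxy)-3-[8-(allyloxy)-2,2-dimethyl-7-(3-methylbut-2-en-1-yl)-2H-chromen-6-yl]-5-fluoro-4H-chromen-4-one (not isolated) | C=CCOc1cc(F)c2c(c1)occ(-c1cc3C=CC(C)(C)Oc3c(OCC=C)c1CC=C(C)C)c2=O | intermediate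
26 | 5,7-bis(allyloxy)-3-[8-(allyloxy)-2,2-dimethyl-7-(3-methylbut-2-en-1-yl)-2H-chromen-6-yl]-4H-chromen-4-one | C=CCOc1cc(OCC=C)c2c(c1)occ(-c1cc3C=CC(C)(C)Oc3c(OCC=C)c1CC=C(C)C)c2=O | intermediate
27 | 5,7-dihydroxy-3-[8-hydroxy-2,2-dimethyl-7-(3-methylbut-2-en-1-yl)-2H-chromen-6-yl]-4H-chromen-4-one | CC(C)=CCc1c(-c2coc3cc(O)cc(O)c3c2=O)cc2c(c1O)OC(C)(C)C=C2 | target

## Step count and least certain steps

Total: 13 steps. Longest linear sequence: 13 steps (1 to 27); 2, 14 and 23 enter as purchased reagents.

**Step 11 (key step).** The likeliest failure is slow closure. The enolate then has time to displace the para fluoride of a second molecule, which is electronically at least as activated as the ortho one, or to lose its formyl carbon to adventitious hydroxide. Fallback, from 14 and 13, returning at 25: the para position is occupied by the O7 allyl ether before closure. Allyloxide 24 (one equivalent, DMF, 60 °C) should convert 14 into 1-(allyloxy)-3,5-difluorobenzene F1. Lithiation of F1 between the two fluorines (n-BuLi, THF, −78 °C) gives 4-(allyloxy)-2,6-difluorophenyllithium F2, which is acylated with 13 as in step 9 to the 4-(allyloxy)-2,6-difluorophenyl ketone F3. Formylation as in step 10 gives the hydroxymethylene ketone F4, and K2CO3 in DMF at about 80 °C should close it to 25, which one further equivalent of 24 carries on to 26. The ring is less activated, so the closure needs more heat, but no competing para fluoride remains.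

**Step 12.** Two things can go wrong: allyloxide adding at C2 and opening ring C, and the second displacement stalling once ring A carries one alkoxy group. Fallback, from 17, returning at 26: the fluorides are exchanged before ring C exists. Condensation of 17 with Me2NCH(OMe)2 (toluene, 80 °C) gives the enaminone F5, which has no acidic α-hydrogen and therefore stays electrophilic. Allyloxide 24 (about two equivalents, THF/DMF, rt to 60 °C) should displace the para and one ortho fluoride to give the 2-fluoro-4,6-bis(allyloxy) enaminone F6. Brief hydrolysis with cold dilute aqueous acid in THF gives the hydroxymethylene ketone F7, and K2CO3 in DMF at 80 °C closes it onto the last ortho fluoride to give 26.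

**Step 9.** Proton transfer from the benzylic amide methylene to 15 may outrun addition, returning 13, and 15 collapses to an aryne if the mixture warms. Fallback, from 13, returning at 17: the amide is reduced with i-Bu2AlH (THF, −78 °C) to the arylacetaldehyde F8, whose carbonyl adds 15 far faster than it enolises. The resulting carbinol F9 (racemic) is oxidised with Dess–Martin periodinane and NaHCO3 in CH2Cl2 to 17.

**Step 7.** The tertiary allyl ether may ionise and lose the C5 unit as isoprene, returning 8, or the group may travel by way of the blocked ortho carbon to the para position. Fallback, from 8, returning at 12: O-allylation with allyl bromide and K2CO3 gives the allyl ether F10. Its Claisen rearrangement (PhNEt2, 190 °C) can only give the 7-allyl phenol F11. Cross-metathesis of F11 with 2-methylbut-2-ene and the second-generation Grubbs catalyst (CH2Cl2, 40 °C) should convert the allyl into the prenyl group of 12; the ring D olefin is a poor metathesis partner.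

## Further compounds

F1 | step 11 | 1-(allyloxy)-3,5-difluorobenzene | C=CCOc1cc(F)cc(F)c1
F2 | step 11 | 4-(allyloxy)-2,6-difluorophenyllithium | [Li]c1c(F)cc(OCC=C)cc1F
F3 | step 11 | 1-[4-(allyloxy)-2,6-difluorophenyl]-2-[8-(allyloxy)-2,2-dimethyl-7-(3-methylbut-2-en-1-yl)-2H-chromen-6-yl]ethan-1-one | O=C(Cc1cc2C=CC(C)(C)Oc2c(OCC=C)c1CC=C(C)C)c1c(F)cc(OCC=C)cc1F
F4 | step 11 | (Z)-1-[4-(allyloxy)-2,6-difluorophenyl]-2-[8-(allyloxy)-2,2-dimethyl-7-(3-methylbut-2-en-1-yl)-2H-chromen-6-yl]-3-hydroxyprop-2-en-1-one | O/C=C(\C(=O)c1c(F)cc(OCC=C)cc1F)c1cc2C=CC(C)(C)Oc2c(OCC=C)c1CC=C(C)C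
F5 | step 12 | (E)-2-[8-(allyloxy)-2,2-dimethyl-7-(3-methylbut-2-en-1-yl)-2H-chromen-6-yl]-3-(dimethylamino)-1-(2,4,6-trifluorophenyl)prop-2-en-1-one | CN(C)/C=C(/C(=O)c1c(F)cc(F)cc1F)c1cc2C=CC(C)(C)Oc2c(OCC=C)c1CC=C(C)C
F6 | step 12 | (E)-1-[2,4-bis(allyloxy)-6-fluorophenyl]-2-[8-(allyloxy)-2,2-dimethyl-7-(3-methylbut-2-en-1-yl)-2H-chromen-6-yl]-3-(dimethylamino)prop-2-en-1-one | CN(C)/C=C(/C(=O)c1c(F)cc(OCC=C)cc1OCC=C)c1cc2C=CC(C)(C)Oc2c(OCC=C)c1CC=C(C)C
F7 | step 12 | (Z)-1-[2,4-bis(allyloxy)-6-fluorophenyl]-2-[8-(allyloxy)-2,2-dimethyl-7-(3-methylbut-2-en-1-yl)-2H-chromen-6-yl]-3-hydroxyprop-2-en-1-one | O/C=C(\C(=O)c1c(F)cc(OCC=C)cc1OCC=C)c1cc2C=CC(C)(C)Oc2c(OCC=C)c1CC=C(C)C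
F8 | step 9 | 2-[8-(allyloxy)-2,2-dimethyl-7-(3-methylbut-2-en-1-yl)-2H-chromen-6-yl]acetaldehyde | O=CCc1cc2C=CC(C)(C)Oc2c(OCC=C)c1CC=C(C)C
F9 | step 9 | 2-[8-(allyloxy)-2,2-dimethyl-7-(3-methylbut-2-en-1-yl)-2H-chromen-6-yl]-1-(2,4,6-trifluorophenyl)ethan-1-ol (racemic) | OC(Cc1cc2C=CC(C)(C)Oc2c(OCC=C)c1CC=C(C)C)c1c(F)cc(F)cc1F
F10 | step 7 | 2-[8-(allyloxy)-2,2-dimethyl-2H-chromen-6-yl]-N-methoxy-N-methylacetamide | CON(C)C(=O)Cc1cc(OCC=C)c2OC(C)(C)C=Cc2c1
F11 | step 7 | 2-(7-allyl-8-hydroxy-2,2-dimethyl-2H-chromen-6-yl)-N-methoxy-N-methylacetamide | CON(C)C(=O)Cc1cc2C=CC(C)(C)Oc2c(O)c1CC=C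
A1 | alternative 1 | 5,7-dihydroxy-3-{2,2-dimethyl-7-(3-methylbut-2-en-1-yl)-8-[(triisopropylsilyl)oxy]-2H-chromen-6-yl}-4H-chromen-4-one | Oc1cc(O)c2c(c1)occ(-c1cc3C=CC(C)(C)Oc3c(O[Si](C(C)C)(C(C)C)C(C)C)c1CC=C(C)C)c2=O
A2 | alternative 1 | 4-[(E)-2-{2,2-dimethyl-7-(3-methylbut-2-en-1-yl)-8-[(triisopropylsilyl)oxy]-2H-chromen-6-yl}ethenyl]morpholine | O1CCN(CC1)/C=C/c1cc2C=CC(C)(C)Oc2c(O[Si](C(C)C)(C(C)C)C(C)C)c1CC=C(C)C
A3 | alternative 1 | 2,4,6-triacetoxybenzoyl chloride | CC(=O)Oc1cc(OC(C)=O)c(C(Cl)=O)c(OC(C)=O)c1
A4 | alternative 2 | 5,7-bis(methoxymethoxy)-3-[8-(methoxymethoxy)-2,2-dimethyl-7-(3-methylbut-2-en-1-yl)-2H-chromen-6-yl]-4H-chromen-4-one | COCOc1cc(OCOC)c2c(c1)occ(-c1cc3C=CC(C)(C)Oc3c(OCOC)c1CC=C(C)C)c2=O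
A5 | alternative 2 | 5,7-bis(methoxymethoxy)-3-{3-(methoxymethoxy)-2-(3-methylbut-2-en-1-yl)-4-[(2-methylbut-3-yn-2-yl)oxy]phenyl}-4H-chromen-4-one | COCOc1cc(OCOC)c2c(c1)occ(-c1ccc(OC(C)(C)C#C)c(OCOC)c1CC=C(C)C)c2=O
A6 | alternative 3 | 5,7-bis(allyloxy)-3-[8-(allyloxy)-2,2-dimethyl-7-(3-methylbut-2-en-1-yl)-2H-chromen-6-yl]-4H-chromen-4-one | C=CCOc1cc(OCC=C)c2c(c1)occ(-c1cc3C=CC(C)(C)Oc3c(OCC=C)c1CC=C(C)C)c2=O
A7 | alternative 3 | (Z)-2-[8-(allyloxy)-2,2-dimethyl-7-(3-methylbut-2-en-1-yl)-2H-chromen-6-yl]-3-[3,5-bis(allyloxy)phenoxy]-N,N-dimethylprop-2-enamide | CN(C)C(=O)/C(=C\Oc1cc(OCC=C)cc(OCC=C)c1)c1cc2C=CC(C)(C)Oc2c(OCC=C)c1CC=C(C)C
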